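**Retrosynthetic overview**

- Ring numbering: C1 bears C7H2OSO3H, C2 Br, C3 Br, C4 OSO3H, C5 OH, C6 Br. The plan rests on the fully substituted benzene ring: the run C3(Br)-C4(O)-C5(O)-C6(Br) is the carbon chain of a 2,5-dibromo-3,4-dialkoxythiophene, and C1(C7)-C2(Br) is a 3-bromopropiolate.
- Key disconnection: C2-C3 and C6-C1, made by Diels-Alder addition of 2,5-dibromo-3,4-dimethoxythiophene 1,1-dioxide to methyl 3-bromopropiolate with loss of SO2. The benzene ring is the only ring formed; the thiophene ring is given up.
- End game: O4 and O5 are told apart on the ester by cleaving the silyl ether of the more acidic para oxygen O4. O4 is sulfated before the ester is reduced and O7 after, so a free para-hydroxyl never sits beside a benzylic leaving group. O5 stays a triisopropylsilyl ether until the last step.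
- Precursors: the dioxide from 3,4-dimethoxythiophene (NBS, then CF3CO3H); the bromoalkyne from methyl propiolate (NBS, AgNO3).

Key step: step 4

Assumption: the target is taken as the free bis(hydrogen sulfate) shown by the SMILES. Such acids keep only as salts, so the last operation releases the acid from its disodium salt in the cold.

**Route**

Step 1
Reactants: 1 3,4-dimethoxythiophene; 2 N-bromosuccinimide
Product: 3 2,5-dibromo-3,4-dimethoxythiophene
Conditions: NBS (2.05 equiv), DMF, −10 °C to 0 °C, dark; product kept cold and used at once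
Reagents that add atoms: N-bromosuccinimide (compound 2), O=C1CCC(=O)N1Br
Why: Electrophilic aromatic bromination; the two α-positions are the only ring C-H sites and are activated by sulfur and the neighbouring methoxy groups, so two equivalents of NBS should give the 2,5-dibromide, which is not stored because such dibromides couple with themselves on standing.

Step 2
Reactants: 3 2,5-dibromo-3,4-dimethoxythiophene
Product: 4 2,5-dibromo-3,4-dimethoxythiophene 1,1-dioxide
Conditions: CF3CO3H (generated in the flask from (CF3CO)2O and urea·H2O2), CH2Cl2, 0 °C to rt, anhydrous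
Reagents that add atoms: trifluoroperacetic acid, OOC(=O)C(F)(F)F
Why: Peracid oxidation of a thiophene at sulfur to the 1,1-dioxide; anhydrous CF3CO3H is electrophilic enough to take a dihalothiophene through the S-oxide to the sulfone, the methoxy groups make the ring more electron-rich than in 2,5-dibromothiophene itself, and the tetrasubstituted dioxide cannot dimerise by a Diels-Alder reaction with itself.

Step 3
Reactants: 5 methyl propiolate; 2 N-bromosuccinimide
Product: 6 methyl 3-bromopropiolate
Conditions: NBS (1.1 equiv), AgNO3 (0.1 equiv), acetone, rt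
Reagents that add atoms: N-bromosuccinimide (compound 2), O=C1CCC(=O)N1Br
Why: AgNO3-catalysed bromination of a terminal alkyne through the silver acetylide, the standard route to 1-bromoalkynes, which the ester tolerates.

Step 4
Reactants: 4 2,5-dibromo-3,4-dimethoxythiophene 1,1-dioxide; 6 methyl 3-bromopropiolate
Product: 8 methyl 2,3,6-tribromo-4,5-dimethoxybenzoate, via thianorbornadiene dioxide cycloadduct 7 (not isolated)
Conditions: 6 (3 equiv), toluene, 110 °C, sealed tube
Reagents that add atoms: none
Why: As a sulfone, 4 no longer has thiophene aromaticity and behaves as a 1,4-dibromo-2,3-dimethoxybutadiene fixed in the cisoid form, electron-rich enough at its inner carbons to pair with the ester-activated alkyne 6; a concerted suprafacial [4+2] cycloaddition joins C3 to C2 and C6 to C1 and gives the 7-thiabicyclo[2.2.1]heptadiene dioxide 7. Compound 7 then expels SO2 in a thermally allowed cheletropic step, which turns the new six-membered carbocycle into the benzene ring with all six substituents in place. The closest known reaction type is the Diels-Alder reaction of tetrasubstituted thiophene 1,1-dioxides with alkynes followed by SO2 extrusion. The one ring formed, the benzene ring, is closed by intermolecular [4+2] cycloaddition across the diene termini and aromatised by the extrusion; the two bridgehead stereocentres of 7 are transient and racemic, and the product has none. No regiochemistry has to be controlled, because 4 has a mirror plane through sulfur and both orientations of 6 give the same arene. The selectivity that matters is cycloaddition ahead of self-reaction, which full substitution of the dioxide secures, and since 7 has no ring hydrogen it can aromatise only by losing SO2 and cannot lose HBr.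

Step 5
Reactants: 8 methyl 2,3,6-tribromo-4,5-dimethoxybenzoate
Product: 9 methyl 2,3,6-tribromo-4,5-dihydroxybenzoate
Conditions: BBr3 (3 equiv), CH2Cl2, −78 °C to 0 °C; then H2O
Reagents that add atoms: none
Why: Lewis acid cleavage of aryl methyl ethers (BBr3 demethylation); both methoxy groups are flanked on each side and twisted out of conjugation, so their oxygens are basic and should be cleaved at or below 0 °C, where the methyl ester survives.

Step 6
Reactants: 9 methyl 2,3,6-tribromo-4,5-dihydroxybenzoate
Product: 10 methyl 2,3,6-tribromo-4,5-bis[(triisopropylsilyl)oxy]benzoate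
Conditions: iPr3SiOTf (2.6 equiv), 2,6-lutidine, CH2Cl2, 0 °C to rt
Reagents that add atoms: triisopropylsilyl trifluoromethanesulfonate, CC(C)[Si](C(C)C)(C(C)C)OS(=O)(=O)C(F)(F)F
Why: Silyl ether formation with a silyl triflate and a hindered base; the triflate is reactive enough for both acidic, ortho-substituted phenols, and the bulky triisopropylsilyl group is chosen because it shifts between neighbouring oxygens far more slowly than smaller silyl groups.

Step 7
Reactants: 10 methyl 2,3,6-tribromo-4,5-bis[(triisopropylsilyl)oxy]benzoate
Product: 11 methyl 2,3,6-tribromo-4-hydroxy-5-[(triisopropylsilyl)oxy]benzoate (O4 free, O5 silylated)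
Conditions: K2CO3 (1.05 equiv), MeOH/THF, −10 °C to 0 °C; then 1 M HCl
Reagents that add atoms: none
Why: Base-mediated methanolysis of an aryl silyl ether, whose rate follows the stability of the departing phenoxide; O4 is para to the ester and meta to two bromines while O5 is only meta to the ester and para to one bromine, so the O4 silyl ether should go first, the phenoxide formed shields the second silyl ether from cleavage, and any silyl shift would also end with silicon on the less acidic O5.

Step 8
Reactants: 11 methyl 2,3,6-tribromo-4-hydroxy-5-[(triisopropylsilyl)oxy]benzoate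
Product: 12 sodium 2,3,5-tribromo-4-(methoxycarbonyl)-6-[(triisopropylsilyl)oxy]phenyl sulfate (sulfate on O4)
Conditions: SO3·pyridine (4 equiv), pyridine, 45 °C; then NaHCO3 (aq)
Reagents that add atoms: sulfur trioxide pyridine complex, O=S(=O)([O-])[n+]1ccccc1; sodium hydrogen carbonate, [Na+].OC([O-])=O
Why: O-Sulfation of a phenol with SO3·pyridine; O4 is the only free hydroxyl, and sulfating it while C7 is still an ester fixes the regiochemistry and means that no para-hydroxybenzyl compound with a leaving group at C7, which could ionise to a para-quinone methide, is ever formed.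

Step 9
Reactants: 12 sodium 2,3,5-tribromo-4-(methoxycarbonyl)-6-[(triisopropylsilyl)oxy]phenyl sulfate
Product: 13 sodium 2,3,5-tribromo-4-(hydroxymethyl)-6-[(triisopropylsilyl)oxy]phenyl sulfate
Conditions: iBu2AlH (5 equiv), THF, −78 °C to rt; then MeOH, Na2C4H4O6 (disodium tartrate, aq)
Reagents that add atoms: none
Why: Reduction of an ester to the primary alcohol with iBu2AlH; sulfate monoester anions do not react with hydride donors, the aryl bromides and the aryl silyl ether are untouched at these temperatures, and excess reagent overcomes the shielding of the carbonyl by the two ortho bromines.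

Step 10
Reactants: 13 sodium 2,3,5-tribromo-4-(hydroxymethyl)-6-[(triisopropylsilyl)oxy]phenyl sulfate
Product: 14 disodium 2,3,5-tribromo-4-[(sulfonatooxy)methyl]-6-[(triisopropylsilyl)oxy]phenyl sulfate
Conditions: SO3·pyridine (3 equiv), DMF, 0 °C to rt; then NaHCO3 (aq)
Reagents that add atoms: sulfur trioxide pyridine complex, O=S(=O)([O-])[n+]1ccccc1; sodium hydrogen carbonate, [Na+].OC([O-])=O
Why: O-Sulfation of a primary alcohol with SO3·pyridine; the benzylic hydroxyl is the only free OH, and the benzylic sulfate formed should not ionise because O4 is already a sulfate and the ring carries three bromines.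

Step 11
Reactants: 14 disodium 2,3,5-tribromo-4-[(sulfonatooxy)methyl]-6-[(triisopropylsilyl)oxy]phenyl sulfate
Product: 16 2,3,5-tribromo-6-hydroxy-4-[(sulfooxy)methyl]phenyl hydrogen sulfate (the target), via disodium salt of the target 15 (not isolated)
Conditions: KHF2 (3 equiv), MeOH, rt; then 1 M HCl to pH 1, 0 °C, desalting on C18 (cold 0.01 M HCl, then MeOH/H2O)
Reagents that add atoms: none
Why: Cleavage of an aryl silyl ether by bifluoride in methanol followed by protonation of the sulfate salt; sulfate monoesters are stable to fluoride, the freed O5 hydroxyl is meta to C7 and cannot expel the benzylic sulfate, and brief cold acid should not hydrolyse either sulfate.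

**Compound list**

1 | 3,4-dimethoxythiophene | COc1cscc1OC | starting material
2 | N-bromosuccinimide | O=C1CCC(=O)N1Br | starting material
3 | 2,5-dibromo-3,4-dimethoxythiophene | COc1c(Br)sc(Br)c1OC | intermediate
4 | 2,5-dibromo-3,4-dimethoxythiophene 1,1-dioxide | COC1=C(Br)S(=O)(=O)C(Br)=C1OC | intermediate
5 | methyl propiolate | C#CC(=O)OC | starting material
6 | methyl 3-bromopropiolate | COC(=O)C#CBr | intermediate
7 | methyl 1,3,4-tribromo-5,6-dimethoxy-7-thiabicyclo[2.2.1]hepta-2,5-diene-2-carboxylate 7,7-dioxide (racemic; bridgehead configuration fixed by the bicycle) | COC(=O)C1=C(Br)C2(Br)C(OC)=C(OC)C1(Br)S2(=O)=O | intermediate (not isolated)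
8 | methyl 2,3,6-tribromo-4,5-dimethoxybenzoate | COC(=O)c1c(Br)c(Br)c(OC)c(OC)c1Br | intermediate
9 | methyl 2,3,6-tribromo-4,5-dihydroxybenzoate | COC(=O)c1c(Br)c(Br)c(O)c(O)c1Br | intermediate
10 | methyl 2,3,6-tribromo-4,5-bis[(triisopropylsilyl)oxy]benzoate | COC(=O)c1c(Br)c(Br)c(O[Si](C(C)C)(C(C)C)C(C)C)c(O[Si](C(C)C)(C(C)C)C(C)C)c1Br | intermediate
11 | methyl 2,3,6-tribromo-4-hydroxy-5-[(triisopropylsilyl)oxy]benzoate | COC(=O)c1c(Br)c(Br)c(O)c(O[Si](C(C)C)(C(C)C)C(C)C)c1Br | intermediate
12 | sodium 2,3,5-tribromo-4-(methoxycarbonyl)-6-[(triisopropylsilyl)oxy]phenyl sulfate | [Na+].COC(=O)c1c(Br)c(Br)c(OS(=O)(=O)[O-])c(O[Si](C(C)C)(C(C)C)C(C)C)c1Br | intermediate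
13 | sodium 2,3,5-tribromo-4-(hydroxymethyl)-6-[(triisopropylsilyl)oxy]phenyl sulfate | [Na+].OCc1c(Br)c(Br)c(OS(=O)(=O)[O-])c(O[Si](C(C)C)(C(C)C)C(C)C)c1Br | intermediate
14 | disodium 2,3,5-tribromo-4-[(sulfonatooxy)methyl]-6-[(triisopropylsilyl)oxy]phenyl sulfate | [Na+].[Na+].[O-]S(=O)(=O)OCc1c(Br)c(Br)c(OS(=O)(=O)[O-])c(O[Si](C(C)C)(C(C)C)C(C)C)c1Br | intermediate
15 | disodium 2,3,5-tribromo-6-hydroxy-4-[(sulfonatooxy)methyl]phenyl sulfate | [Na+].[Na+].[O-]S(=O)(=O)OCc1c(Br)c(Br)c(OS(=O)(=O)[O-])c(O)c1Br | intermediate (not isolated)
16 | 2,3,5-tribromo-6-hydroxy-4-[(sulfooxy)methyl]phenyl hydrogen sulfate (CNP0213554.0; no stereocentre) | O=S(=O)(O)OCc1c(Br)c(O)c(OS(=O)(=O)O)c(Br)c1Br | target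

**Step count and risks**

Total step count: 11. Longest linear sequence: 10 steps (steps 1, 2 and 4 to 11, from 3,4-dimethoxythiophene); step 3 is the side branch.

Steps most likely to fail:

Step 4. The cycloaddition may be slower than thermal breakdown or oligomerisation of the bromoalkyne and of the push-pull dioxide, so that little adduct forms. The fallback sets out from 4 and swaps the alkyne for an alkene dienophile, commercial methyl 2-bromoacrylate, in toluene at 80 to 110 °C. The [4+2] adduct methyl 1,2,4-tribromo-5,6-dimethoxy-7-thiabicyclo[2.2.1]hept-5-ene-2-carboxylate 7,7-dioxide F1 should lose SO2 to methyl 1,2,5-tribromo-3,4-dimethoxycyclohexa-2,4-diene-1-carboxylate F2. F2 aromatises by loss of HBr (Et3N) to methyl 2,5-dibromo-3,4-dimethoxybenzoate F3. The single free ring position of F3, para to a methoxy group, is then brominated (Br2, AcOH, 50 °C) to give 8, where the route is rejoined.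

Step 2. The peracid may attack the methoxy-substituted C=C bonds, or the acidic medium may hydrolyse the β-methoxy vinyl sulfone, faster than sulfur is oxidised twice; compound 3 may also couple with itself before it reacts. The fallback sets out from 1 and avoids 3. Double lithiation at the α-positions (n-BuLi, TMEDA, THF, −78 °C to 0 °C) and quenching with Me3SiCl gives 3,4-dimethoxy-2,5-bis(trimethylsilyl)thiophene F4. Oxidation with mCPBA in CH2Cl2 gives 3,4-dimethoxy-2,5-bis(trimethylsilyl)thiophene 1,1-dioxide F5; α-silyl thiophenes are oxidised cleanly at sulfur and the silyl groups shield the ring carbons. Ipso-bromodesilylation with Br2 and AgBF4 in CH2Cl2 at 0 °C then gives 4, where the route is rejoined.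

Step 7. The two silyl ethers may not be told apart well enough, because the ester lies between two bromines and is twisted out of conjugation with O4; the result would be a mixture of monosilyl isomers and some fully desilylated catechol. The fallback sets out from 8 and does the differentiation at the aldehyde level, where the small formyl group can stay close to the ring plane and widens the gap between O4 and O5. Reduction of 8 with iBu2AlH gives (2,3,6-tribromo-4,5-dimethoxyphenyl)methanol F6, and Swern oxidation ((COCl)2, DMSO, Et3N) gives 2,3,6-tribromo-4,5-dimethoxybenzaldehyde F7. BBr3 then gives 2,3,6-tribromo-4,5-dihydroxybenzaldehyde F8, and iPr3SiOTf with 2,6-lutidine gives 2,3,6-tribromo-4,5-bis[(triisopropylsilyl)oxy]benzaldehyde F9. K2CO3 in MeOH/THF gives 2,3,6-tribromo-4-hydroxy-5-[(triisopropylsilyl)oxy]benzaldehyde F10, and SO3·pyridine followed by NaHCO3 gives sodium 2,3,5-tribromo-4-formyl-6-[(triisopropylsilyl)oxy]phenyl sulfate F11. NaBH4 in MeOH at 0 °C reduces the aldehyde to 13, where the route is rejoined.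

**Further compounds**

F1 | step 4 | methyl 1,2,4-tribromo-5,6-dimethoxy-7-thiabicyclo[2.2.1]hept-5-ene-2-carboxylate 7,7-dioxide (racemic, mixture of diastereomers) | COC(=O)C1(Br)CC2(Br)C(OC)=C(OC)C1(Br)S2(=O)=O
F2 | step 4 | methyl 1,2,5-tribromo-3,4-dimethoxycyclohexa-2,4-diene-1-carboxylate (racemic) | COC(=O)C1(Br)CC(Br)=C(OC)C(OC)=C1Br
F3 | step 4 | methyl 2,5-dibromo-3,4-dimethoxybenzoate | COC(=O)c1cc(Br)c(OC)c(OC)c1Br
F4 | step 2 | 3,4-dimethoxy-2,5-bis(trimethylsilyl)thiophene | COc1c([Si](C)(C)C)sc([Si](C)(C)C)c1OC
F5 | step 2 | 3,4-dimethoxy-2,5-bis(trimethylsilyl)thiophene 1,1-dioxide | COC1=C([Si](C)(C)C)S(=O)(=O)C([Si](C)(C)C)=C1OC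
F6 | step 7 | (2,3,6-tribromo-4,5-dimethoxyphenyl)methanol | COc1c(OC)c(Br)c(CO)c(Br)c1Br
F7 | step 7 | 2,3,6-tribromo-4,5-dimethoxybenzaldehyde | COc1c(OC)c(Br)c(C=O)c(Br)c1Br
F8 | step 7 | 2,3,6-tribromo-4,5-dihydroxybenzaldehyde | O=Cc1c(Br)c(Br)c(O)c(O)c1Br
F9 | step 7 | 2,3,6-tribromo-4,5-bis[(triisopropylsilyl)oxy]benzaldehyde | O=Cc1c(Br)c(Br)c(O[Si](C(C)C)(C(C)C)C(C)C)c(O[Si](C(C)C)(C(C)C)C(C)C)c1Br
F10 | step 7 | 2,3,6-tribromo-4-hydroxy-5-[(triisopropylsilyl)oxy]benzaldehyde | O=Cc1c(Br)c(Br)c(O)c(O[Si](C(C)C)(C(C)C)C(C)C)c1Br
F11 | step 7 | sodium 2,3,5-tribromo-4-formyl-6-[(triisopropylsilyl)oxy]phenyl sulfate | [Na+].O=Cc1c(Br)c(Br)c(OS(=O)(=O)[O-])c(O[Si](C(C)C)(C(C)C)C(C)C)c1Br
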